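The route rests on disconnecting the ring-fusion bond C7–C8 shared by the cyclohexane (C5–C10) and the α-methylene-γ-butyrolactone: C7 is the γ-carbon of a 2-(methoxycarbonyl)allyl unit and C8 a carbinol carbon. A divalent-chromium intramolecular allylation of an acyclic ω-formyl (Z)-2-(bromomethyl)enoate closes the carbocycle, sets C7 and C8, creates the exocyclic methylene and leads on to the cis-fused lactone. The open-chain precursor carries the C5/C6/C9/C10 stereotetrad, assembled by a chelate-controlled dianionic Ireland–Claisen rearrangement that joins an aldol-derived β-hydroxy ester to a Morita–Baylis–Hillman-derived allylic alcohol.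

Key step: step 19

Remark: atoms carry elemane-type numbers throughout: C10 (quaternary; methyl C14; vinyl C1=C2), C5 (bearing C4(=C3H2)–C15H2OH), C6 (OH), C7 (bearing C11(=C13H2)–C12 carbonyl), C8 (lactone oxygen), C9 (isobutyrate); the target is (5S,6R,7S,8S,9R,10S). Compounds 1, 2 and 5 are taken as commercial.

Step 1
Reactants: 1 (R)-4-benzyl-3-propanoyl-1,3-thiazolidine-2-thione; 2 2-[(4-methoxybenzyl)oxy]acetaldehyde
Product: 4 (R)-4-benzyl-3-[(2R,3R)-3-hydroxy-4-(4-methoxybenzyloxy)-2-methylbutanoyl]-1,3-thiazolidine-2-thione, via trichlorotitanium enolate 3 (not isolated)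
Conditions: TiCl4, iPr2NEt, N-methyl-2-pyrrolidone, CH2Cl2, 0 °C; then 2, −78 → 0 °C
Reagents that add atoms: none
Why: Auxiliary-controlled titanium-enolate syn-aldol of an N-acylthiazolidinethione, in which the (Z)-enolate should add through a chair Zimmerman–Traxler transition state on the face away from the benzyl group and so fix the carbinol carbon (future C9) as R; the α-methyl centre is erased again in step 7.

Step 2
Reactants: 5 (S)-2,2-dimethyl-1,3-dioxolane-4-carbaldehyde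
Product: 6 methyl 2-{[(4S)-2,2-dimethyl-1,3-dioxolan-4-yl](hydroxy)methyl}prop-2-enoate (both carbinol epimers)
Conditions: methyl acrylate (excess), 1,4-diazabicyclo[2.2.2]octane (cat.), 23 °C
Reagents that add atoms: methyl acrylate, C=CC(=O)OC
Why: Morita–Baylis–Hillman reaction of an activated α-alkoxy aldehyde; the new carbinol centre needs no control because it becomes sp2 in step 3, and the dioxolane carbon of 5 becomes C6 of the target.

Step 3
Reactants: 6 methyl 2-{[(4S)-2,2-dimethyl-1,3-dioxolan-4-yl](hydroxy)methyl}prop-2-enoate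
Product: 7 methyl (Z)-2-(bromomethyl)-3-[(4R)-2,2-dimethyl-1,3-dioxolan-4-yl]prop-2-enoate
Conditions: N-bromosuccinimide, Me2S, CH2Cl2, 0 → 23 °C
Reagents that add atoms: N-bromosuccinimide, O=C1CCC(=O)N1Br
Why: Bromination of the Morita–Baylis–Hillman alcohol with allylic transposition (SN2′) should give the thermodynamically preferred trisubstituted enoate, with the dioxolane cis to CH2Br and trans to the ester.

Step 4
Reactants: 7 methyl (Z)-2-(bromomethyl)-3-[(4R)-2,2-dimethyl-1,3-dioxolan-4-yl]prop-2-enoate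
Product: 8 methyl (E)-3-[(4R)-2,2-dimethyl-1,3-dioxolan-4-yl]-2-[(4-methoxyphenoxy)methyl]prop-2-enoate
Conditions: 4-methoxyphenol, K2CO3, acetone, 23 °C
Reagents that add atoms: 4-methoxyphenol, COc1ccc(O)cc1
Why: Williamson ether synthesis (SN2 at the primary allylic bromide) installs the future C15 oxygen as a 4-methoxyphenyl ether without changing the alkene geometry.

Step 5
Reactants: 8 methyl (E)-3-[(4R)-2,2-dimethyl-1,3-dioxolan-4-yl]-2-[(4-methoxyphenoxy)methyl]prop-2-enoate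
Product: 9 (Z)-3-[(4R)-2,2-dimethyl-1,3-dioxolan-4-yl]-2-[(4-methoxyphenoxy)methyl]prop-2-en-1-ol
Conditions: iBu2AlH, CH2Cl2, −78 °C
Reagents that add atoms: none
Why: 1,2-Reduction of the conjugated ester by iBu2AlH gives the allylic alcohol whose CH2OH (future C3) is trans to the dioxolane, the geometry required in step 7.

Step 6
Reactants: 4 (R)-4-benzyl-3-[(2R,3R)-3-hydroxy-4-(4-methoxybenzyloxy)-2-methylbutanoyl]-1,3-thiazolidine-2-thione; 9 (Z)-3-[(4R)-2,2-dimethyl-1,3-dioxolan-4-yl]-2-[(4-methoxyphenoxy)methyl]prop-2-en-1-ol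
Product: 10 (E)-3-[(4R)-2,2-dimethyl-1,3-dioxolan-4-yl]-2-[(4-methoxyphenoxy)methyl]prop-2-en-1-yl (2R,3R)-3-hydroxy-4-(4-methoxybenzyloxy)-2-methylbutanoate (alkene geometry unchanged; descriptor changes by priority only)
Conditions: 4-(dimethylamino)pyridine (cat.), CH2Cl2, 23 °C
Reagents that add atoms: none
Why: Nucleophilic acyl substitution on the activated N-acylthiazolidinethione by the primary allylic alcohol gives the ester directly and releases the auxiliary, the hindered secondary β-hydroxyl being much less reactive.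

Step 7
Reactants: 10 (E)-3-[(4R)-2,2-dimethyl-1,3-dioxolan-4-yl]-2-[(4-methoxyphenoxy)methyl]prop-2-en-1-yl (2R,3R)-3-hydroxy-4-(4-methoxybenzyloxy)-2-methylbutanoate
Product: 12 (2S,3R)-2-{(1S)-1-[(4R)-2,2-dimethyl-1,3-dioxolan-4-yl]-2-[(4-methoxyphenoxy)methyl]prop-2-en-1-yl}-3-hydroxy-4-(4-methoxybenzyloxy)-2-methylbutanoic acid, via dilithium enolate alkoxide 11 (not isolated)
Conditions: LiN(iPr)2 (2.3 equiv), THF, −78 °C; then 23 → 50 °C; aq. HCl
Reagents that add atoms: none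
Why: Dianionic Ireland–Claisen rearrangement of a β-hydroxy ester: lithium chelation between alkoxide and enolate oxygens fixes the enolate geometry (C9 cis to O–Li) and, as in Fráter–Seebach alkylations, the new C10–C5 bond should form anti to the C8 branch (sets C10), while in the chair transition state C6 is equatorial and allylic 1,3-strain with CH2OAr holds H6 in the alkene plane so that C5 is bonded anti to the dioxolane C–O bond (sets C5; matched case).

Step 8
Reactants: 12 (2S,3R)-2-{(1S)-1-[(4R)-2,2-dimethyl-1,3-dioxolan-4-yl]-2-[(4-methoxyphenoxy)methyl]prop-2-en-1-yl}-3-hydroxy-4-(4-methoxybenzyloxy)-2-methylbutanoic acid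
Product: 13 (2R,3R)-2-{(1S)-1-[(4R)-2,2-dimethyl-1,3-dioxolan-4-yl]-2-[(4-methoxyphenoxy)methyl]prop-2-en-1-yl}-4-(4-methoxybenzyloxy)-2-methylbutane-1,3-diol
Conditions: LiAlH4, THF, 0 → 40 °C
Reagents that add atoms: none
Why: Hydride reduction of the carboxylic acid to the neopentyl primary alcohol (future C1), with acetal, ethers and alkenes inert.

Step 9
Reactants: 13 (2R,3R)-2-{(1S)-1-[(4R)-2,2-dimethyl-1,3-dioxolan-4-yl]-2-[(4-methoxyphenoxy)methyl]prop-2-en-1-yl}-4-(4-methoxybenzyloxy)-2-methylbutane-1,3-diol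
Product: 14 (2S,3R)-2-{(1S)-1-[(4R)-2,2-dimethyl-1,3-dioxolan-4-yl]-2-[(4-methoxyphenoxy)methyl]prop-2-en-1-yl}-3-hydroxy-4-(4-methoxybenzyloxy)-2-methylbutanal
Conditions: 2,2,6,6-tetramethylpiperidin-1-oxyl (cat.), PhI(OAc)2, CH2Cl2, 23 °C
Reagents that add atoms: none
Why: Oxoammonium-mediated oxidation is selective for the primary over the secondary alcohol, and the aldehyde has a quaternary α-carbon so it can neither enolize nor dehydrate.

Step 10
Reactants: 14 (2S,3R)-2-{(1S)-1-[(4R)-2,2-dimethyl-1,3-dioxolan-4-yl]-2-[(4-methoxyphenoxy)methyl]prop-2-en-1-yl}-3-hydroxy-4-(4-methoxybenzyloxy)-2-methylbutanal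
Product: 15 (2R,3S,4S)-4-[(4R)-2,2-dimethyl-1,3-dioxolan-4-yl]-3-formyl-1-(4-methoxybenzyloxy)-5-[(4-methoxyphenoxy)methyl]-3-methylhex-5-en-2-yl 2-methylpropanoate
Conditions: isobutyryl chloride, pyridine, 4-(dimethylamino)pyridine (cat.), CH2Cl2, 0 → 23 °C
Reagents that add atoms: isobutyryl chloride, CC(C)C(=O)Cl
Why: Acylation of the only free hydroxyl installs the C9 isobutyrate of the target and removes the retro-aldol pathway before the basic step 11.

Step 11
Reactants: 15 (2R,3S,4S)-4-[(4R)-2,2-dimethyl-1,3-dioxolan-4-yl]-3-formyl-1-(4-methoxybenzyloxy)-5-[(4-methoxyphenoxy)methyl]-3-methylhex-5-en-2-yl 2-methylpropanoate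
Product: 16 (2R,3S,4S)-4-[(4R)-2,2-dimethyl-1,3-dioxolan-4-yl]-3-ethenyl-1-(4-methoxybenzyloxy)-5-[(4-methoxyphenoxy)methyl]-3-methylhex-5-en-2-yl 2-methylpropanoate
Conditions: Ph3PCH3Br, KN(SiMe3)2, THF, 0 °C; then 15, −78 → 0 °C
Reagents that add atoms: methyltriphenylphosphonium bromide, C[P+](c1ccccc1)(c1ccccc1)c1ccccc1.[Br-]
Why: Wittig methylenation turns the non-enolizable aldehyde into the C1=C2 vinyl group, the ylide reacting far faster with the aldehyde than with the hindered ester.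

Step 12
Reactants: 16 (2R,3S,4S)-4-[(4R)-2,2-dimethyl-1,3-dioxolan-4-yl]-3-ethenyl-1-(4-methoxybenzyloxy)-5-[(4-methoxyphenoxy)methyl]-3-methylhex-5-en-2-yl 2-methylpropanoate
Product: 17 (2R,3S,4S)-4-[(1R)-1,2-dihydroxyethyl]-3-ethenyl-1-(4-methoxybenzyloxy)-5-[(4-methoxyphenoxy)methyl]-3-methylhex-5-en-2-yl 2-methylpropanoate
Conditions: AcOH/H2O (4:1), 40 °C
Reagents that add atoms: none
Why: Acid-catalysed acetal hydrolysis frees the C6/C7 diol while the ester and the benzyl and aryl ethers are stable.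

Step 13
Reactants: 17 (2R,3S,4S)-4-[(1R)-1,2-dihydroxyethyl]-3-ethenyl-1-(4-methoxybenzyloxy)-5-[(4-methoxyphenoxy)methyl]-3-methylhex-5-en-2-yl 2-methylpropanoate
Product: 18 (2R,3S,4S)-4-[(1R)-1,2-bis(triethylsilyloxy)ethyl]-3-ethenyl-1-(4-methoxybenzyloxy)-5-[(4-methoxyphenoxy)methyl]-3-methylhex-5-en-2-yl 2-methylpropanoate
Conditions: Et3SiOTf, 2,6-lutidine, CH2Cl2, −78 °C
Reagents that add atoms: triethylsilyl trifluoromethanesulfonate, CC[Si](CC)(CC)OS(=O)(=O)C(F)(F)F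
Why: Silylation of both hydroxyls prepares the primary/secondary differentiation used in step 14.

Step 14
Reactants: 18 (2R,3S,4S)-4-[(1R)-1,2-bis(triethylsilyloxy)ethyl]-3-ethenyl-1-(4-methoxybenzyloxy)-5-[(4-methoxyphenoxy)methyl]-3-methylhex-5-en-2-yl 2-methylpropanoate
Product: 19 (2R,3S,4S)-3-ethenyl-1-(4-methoxybenzyloxy)-5-[(4-methoxyphenoxy)methyl]-3-methyl-4-[(1R)-2-oxo-1-(triethylsilyloxy)ethyl]hex-5-en-2-yl 2-methylpropanoate
Conditions: (COCl)2, Me2SO, CH2Cl2, −78 → −40 °C; then Et3N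
Reagents that add atoms: none
Why: Under Swern conditions a primary triethylsilyl ether is cleaved and oxidized in place to the aldehyde while the secondary silyl ether survives (oxidative desilylation), giving the C7 aldehyde with O6 still protected.

Step 15
Reactants: 19 (2R,3S,4S)-3-ethenyl-1-(4-methoxybenzyloxy)-5-[(4-methoxyphenoxy)methyl]-3-methyl-4-[(1R)-2-oxo-1-(triethylsilyloxy)ethyl]hex-5-en-2-yl 2-methylpropanoate
Product: 20 methyl (4R,5S,6S,7R)-6-ethenyl-3-hydroxy-8-(4-methoxybenzyloxy)-5-[3-(4-methoxyphenoxy)prop-1-en-2-yl]-6-methyl-2-methylidene-7-(2-methylpropanoyloxy)-4-(triethylsilyloxy)octanoate (both C3 epimers)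
Conditions: methyl propiolate, iBu2AlH, N-methylmorpholine N-oxide, THF, 0 °C; then 19, 0 → 23 °C
Reagents that add atoms: methyl propiolate, C#CC(=O)OC
Why: Hydroalumination of methyl propiolate gives an α-(methoxycarbonyl)vinylalane that adds to the hindered aldehyde (vinylalumination) to give the Morita–Baylis–Hillman-type adduct; the new carbinol centre is removed in step 16.

Step 16
Reactants: 20 methyl (4R,5S,6S,7R)-6-ethenyl-3-hydroxy-8-(4-methoxybenzyloxy)-5-[3-(4-methoxyphenoxy)prop-1-en-2-yl]-6-methyl-2-methylidene-7-(2-methylpropanoyloxy)-4-(triethylsilyloxy)octanoate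
Product: 21 methyl (2Z,4S,5S,6S,7R)-2-(bromomethyl)-6-ethenyl-8-(4-methoxybenzyloxy)-5-[3-(4-methoxyphenoxy)prop-1-en-2-yl]-6-methyl-7-(2-methylpropanoyloxy)-4-(triethylsilyloxy)oct-2-enoate
Conditions: N-bromosuccinimide, Me2S, CH2Cl2, 0 °C
Reagents that add atoms: N-bromosuccinimide, O=C1CCC(=O)N1Br
Why: SN2′ bromination as in step 3 should deliver the (Z)-2-(bromomethyl)enoate with C6 cis to CH2Br, the geometry that later enforces the cis ring fusion.

Step 17
Reactants: 21 methyl (2Z,4S,5S,6S,7R)-2-(bromomethyl)-6-ethenyl-8-(4-methoxybenzyloxy)-5-[3-(4-methoxyphenoxy)prop-1-en-2-yl]-6-methyl-7-(2-methylpropanoyloxy)-4-(triethylsilyloxy)oct-2-enoate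
Product: 22 methyl (2Z,4S,5S,6S,7R)-2-(bromomethyl)-6-ethenyl-8-hydroxy-5-[3-(4-methoxyphenoxy)prop-1-en-2-yl]-6-methyl-7-(2-methylpropanoyloxy)-4-(triethylsilyloxy)oct-2-enoate
Conditions: 2,3-dichloro-5,6-dicyano-1,4-benzoquinone, CH2Cl2/pH 7 buffer, 0 °C
Reagents that add atoms: none
Why: Oxidative cleavage of the 4-methoxybenzyl ether by benzylic hydride abstraction frees the C8 alcohol, the 4-methoxyphenyl ether (no benzylic C–H) being untouched; the alcohol is carried on at once to forestall acyl migration from O9.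

Step 18
Reactants: 22 methyl (2Z,4S,5S,6S,7R)-2-(bromomethyl)-6-ethenyl-8-hydroxy-5-[3-(4-methoxyphenoxy)prop-1-en-2-yl]-6-methyl-7-(2-methylpropanoyloxy)-4-(triethylsilyloxy)oct-2-enoate
Product: 23 methyl (2Z,4S,5S,6S,7R)-2-(bromomethyl)-6-ethenyl-5-[3-(4-methoxyphenoxy)prop-1-en-2-yl]-6-methyl-7-(2-methylpropanoyloxy)-8-oxo-4-(triethylsilyloxy)oct-2-enoate
Conditions: Dess–Martin periodinane, NaHCO3, CH2Cl2, 0 → 23 °C
Reagents that add atoms: none
Why: Buffered periodinane oxidation gives the α-acyloxy aldehyde without epimerizing C9 or disturbing the allylic bromide.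

Step 19
Reactants: 23 methyl (2Z,4S,5S,6S,7R)-2-(bromomethyl)-6-ethenyl-5-[3-(4-methoxyphenoxy)prop-1-en-2-yl]-6-methyl-7-(2-methylpropanoyloxy)-8-oxo-4-(triethylsilyloxy)oct-2-enoate
Product: 25 (5S,6R,7R,8S,9R,10S)-9-isobutyryloxy-15-(4-methoxyphenoxy)-6-(triethylsilyloxy)elema-1,3,11(13)-trien-12,8-olide, via hydroxy ester 24 (not isolated)
Conditions: CrCl2 (6 equiv), THF (0.005 M), 23 °C; aq. NH4Cl; then pyridinium p-toluenesulfonate (cat.), benzene, 40 °C
Reagents that add atoms: none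
Why: Two equivalents of divalent chromium insert into the allylic C13–Br bond to give an allylchromium species of trivalent chromium that adds through its γ-carbon C7 to the C8 aldehyde with transposition of the double bond to C11=C13, and the cis-disposed C8 oxygen then attacks the C12 methyl ester. The closest known reaction type is the intramolecular Nozaki–Hiyama–Kishi (Barbier-type) cyclization of ω-formyl 2-(bromomethyl)alk-2-enoates to fused α-methylene-γ-butyrolactones. The cyclohexane closes by 6-exo-trig attack of C7 on the carbonyl carbon C8 and the lactone by 5-exo-trig acyl substitution of O8 at C12. C7 is controlled by allylic 1,3-strain across C7=C11, which keeps H6 in the alkene plane so that C8 must approach from the face carrying C5 in a chair with the C5, C6 and C9 substituents equatorial, placing C11 equatorial and trans to O6; C8 is controlled by the (Z)-geometry of the allyl unit (C6 cis to CH2–Cr), which forces a cis-decalin-like closed Zimmerman–Traxler array with the aldehyde oxygen axial, hence the cis ring fusion. The step needs γ- over α-attack, cis over trans fusion and no intermolecular coupling or acyl migration from O9; these should be secured by the cyclic six-membered transition state, the defined (Z)-bromide, high dilution and the weakly basic alkoxide of trivalent chromium.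

Step 20
Reactants: 25 (5S,6R,7R,8S,9R,10S)-9-isobutyryloxy-15-(4-methoxyphenoxy)-6-(triethylsilyloxy)elema-1,3,11(13)-trien-12,8-olide
Product: 27 (5S,6R,7S,8S,9R,10S)-6,15-dihydroxy-9-isobutyryloxyelema-1,3,11(13)-trien-12,8-olide (CNP0298885.1), via triethylsilyl ether 26 (not isolated)
Conditions: (NH4)2Ce(NO3)6, MeCN/H2O (4:1), 0 → 23 °C
Reagents that add atoms: none
Why: Oxidation of the 4-methoxyphenyl ether by tetravalent cerium to the quinone releases the C15 alcohol, and the acidic aqueous medium should hydrolyse the secondary triethylsilyl ether, leaving lactone, isobutyrate and alkenes intact.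

Compound list
1 | (R)-4-benzyl-3-propanoyl-1,3-thiazolidine-2-thione | CCC(=O)N1[C@H](Cc2ccccc2)CSC1=S | starting material
2 | 2-[(4-methoxybenzyl)oxy]acetaldehyde | COc1ccc(COCC=O)cc1 | starting material
3 | trichlorotitanium (Z)-enolate of 1 | C/C=C(\O[Ti](Cl)(Cl)Cl)N1[C@H](Cc2ccccc2)CSC1=S | intermediate
4 | (R)-4-benzyl-3-[(2R,3R)-3-hydroxy-4-(4-methoxybenzyloxy)-2-methylbutanoyl]-1,3-thiazolidine-2-thione | O=C([C@H](C)[C@@H](O)COCc1ccc(OC)cc1)N1[C@H](Cc2ccccc2)CSC1=S | intermediate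
5 | (S)-2,2-dimethyl-1,3-dioxolane-4-carbaldehyde | O=C[C@H]1OC(C)(C)OC1 | starting material
6 | methyl 2-{[(4S)-2,2-dimethyl-1,3-dioxolan-4-yl](hydroxy)methyl}prop-2-enoate (carbinol epimers) | C=C(C(=O)OC)C(O)[C@H]1OC(C)(C)OC1 | intermediate
7 | methyl (Z)-2-(bromomethyl)-3-[(4R)-2,2-dimethyl-1,3-dioxolan-4-yl]prop-2-enoate | COC(=O)/C(CBr)=C/[C@H]1OC(C)(C)OC1 | intermediate
8 | methyl (E)-3-[(4R)-2,2-dimethyl-1,3-dioxolan-4-yl]-2-[(4-methoxyphenoxy)methyl]prop-2-enoate | COC(=O)/C(COc1ccc(OC)cc1)=C/[C@H]1OC(C)(C)OC1 | intermediate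
9 | (Z)-3-[(4R)-2,2-dimethyl-1,3-dioxolan-4-yl]-2-[(4-methoxyphenoxy)methyl]prop-2-en-1-ol | OC/C(COc1ccc(OC)cc1)=C/[C@H]1OC(C)(C)OC1 | intermediate
10 | (E)-3-[(4R)-2,2-dimethyl-1,3-dioxolan-4-yl]-2-[(4-methoxyphenoxy)methyl]prop-2-en-1-yl (2R,3R)-3-hydroxy-4-(4-methoxybenzyloxy)-2-methylbutanoate | O=C(OC/C(COc1ccc(OC)cc1)=C/[C@H]1OC(C)(C)OC1)[C@H](C)[C@@H](O)COCc1ccc(OC)cc1 | intermediate
11 | dilithium enolate alkoxide of 10 (C9 cis to the enolate oxygen) | [Li+].[Li+].[O-]/C(OC/C(COc1ccc(OC)cc1)=C/[C@H]1OC(C)(C)OC1)=C(C)\[C@@H]([O-])COCc1ccc(OC)cc1 | intermediate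
12 | (2S,3R)-2-{(1S)-1-[(4R)-2,2-dimethyl-1,3-dioxolan-4-yl]-2-[(4-methoxyphenoxy)methyl]prop-2-en-1-yl}-3-hydroxy-4-(4-methoxybenzyloxy)-2-methylbutanoic acid | OC(=O)[C@@]([C@@H](O)COCc1ccc(OC)cc1)(C)[C@H](C(=C)COc1ccc(OC)cc1)[C@H]1OC(C)(C)OC1 | intermediate
13 | (2R,3R)-2-{(1S)-1-[(4R)-2,2-dimethyl-1,3-dioxolan-4-yl]-2-[(4-methoxyphenoxy)methyl]prop-2-en-1-yl}-4-(4-methoxybenzyloxy)-2-methylbutane-1,3-diol | OC[C@@]([C@@H](O)COCc1ccc(OC)cc1)(C)[C@H](C(=C)COc1ccc(OC)cc1)[C@H]1OC(C)(C)OC1 | intermediate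
14 | (2S,3R)-2-{(1S)-1-[(4R)-2,2-dimethyl-1,3-dioxolan-4-yl]-2-[(4-methoxyphenoxy)methyl]prop-2-en-1-yl}-3-hydroxy-4-(4-methoxybenzyloxy)-2-methylbutanal | O=C[C@@]([C@@H](O)COCc1ccc(OC)cc1)(C)[C@H](C(=C)COc1ccc(OC)cc1)[C@H]1OC(C)(C)OC1 | intermediate
15 | (2R,3S,4S)-4-[(4R)-2,2-dimethyl-1,3-dioxolan-4-yl]-3-formyl-1-(4-methoxybenzyloxy)-5-[(4-methoxyphenoxy)methyl]-3-methylhex-5-en-2-yl 2-methylpropanoate | O=C[C@@]([C@@H](OC(=O)C(C)C)COCc1ccc(OC)cc1)(C)[C@H](C(=C)COc1ccc(OC)cc1)[C@H]1OC(C)(C)OC1 | intermediate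
16 | (2R,3S,4S)-4-[(4R)-2,2-dimethyl-1,3-dioxolan-4-yl]-3-ethenyl-1-(4-methoxybenzyloxy)-5-[(4-methoxyphenoxy)methyl]-3-methylhex-5-en-2-yl 2-methylpropanoate | C=C[C@@]([C@@H](OC(=O)C(C)C)COCc1ccc(OC)cc1)(C)[C@H](C(=C)COc1ccc(OC)cc1)[C@H]1OC(C)(C)OC1 | intermediate
17 | (2R,3S,4S)-4-[(1R)-1,2-dihydroxyethyl]-3-ethenyl-1-(4-methoxybenzyloxy)-5-[(4-methoxyphenoxy)methyl]-3-methylhex-5-en-2-yl 2-methylpropanoate | C=C[C@@]([C@@H](OC(=O)C(C)C)COCc1ccc(OC)cc1)(C)[C@H](C(=C)COc1ccc(OC)cc1)[C@@H](O)CO | intermediate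
18 | (2R,3S,4S)-4-[(1R)-1,2-bis(triethylsilyloxy)ethyl]-3-ethenyl-1-(4-methoxybenzyloxy)-5-[(4-methoxyphenoxy)methyl]-3-methylhex-5-en-2-yl 2-methylpropanoate | C=C[C@@]([C@@H](OC(=O)C(C)C)COCc1ccc(OC)cc1)(C)[C@H](C(=C)COc1ccc(OC)cc1)[C@@H](O[Si](CC)(CC)CC)CO[Si](CC)(CC)CC | intermediate
19 | (2R,3S,4S)-3-ethenyl-1-(4-methoxybenzyloxy)-5-[(4-methoxyphenoxy)methyl]-3-methyl-4-[(1R)-2-oxo-1-(triethylsilyloxy)ethyl]hex-5-en-2-yl 2-methylpropanoate | C=C[C@@]([C@@H](OC(=O)C(C)C)COCc1ccc(OC)cc1)(C)[C@H](C(=C)COc1ccc(OC)cc1)[C@@H](O[Si](CC)(CC)CC)C=O | intermediate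
20 | methyl (4R,5S,6S,7R)-6-ethenyl-3-hydroxy-8-(4-methoxybenzyloxy)-5-[3-(4-methoxyphenoxy)prop-1-en-2-yl]-6-methyl-2-methylidene-7-(2-methylpropanoyloxy)-4-(triethylsilyloxy)octanoate (C3 epimers) | C=C[C@@]([C@@H](OC(=O)C(C)C)COCc1ccc(OC)cc1)(C)[C@H](C(=C)COc1ccc(OC)cc1)[C@@H](O[Si](CC)(CC)CC)C(O)C(=C)C(=O)OC | intermediate
21 | methyl (2Z,4S,5S,6S,7R)-2-(bromomethyl)-6-ethenyl-8-(4-methoxybenzyloxy)-5-[3-(4-methoxyphenoxy)prop-1-en-2-yl]-6-methyl-7-(2-methylpropanoyloxy)-4-(triethylsilyloxy)oct-2-enoate | C=C[C@@]([C@@H](OC(=O)C(C)C)COCc1ccc(OC)cc1)(C)[C@H](C(=C)COc1ccc(OC)cc1)[C@@H](O[Si](CC)(CC)CC)/C=C(\CBr)C(=O)OC | intermediate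
22 | methyl (2Z,4S,5S,6S,7R)-2-(bromomethyl)-6-ethenyl-8-hydroxy-5-[3-(4-methoxyphenoxy)prop-1-en-2-yl]-6-methyl-7-(2-methylpropanoyloxy)-4-(triethylsilyloxy)oct-2-enoate | C=C[C@@]([C@@H](OC(=O)C(C)C)CO)(C)[C@H](C(=C)COc1ccc(OC)cc1)[C@@H](O[Si](CC)(CC)CC)/C=C(\CBr)C(=O)OC | intermediate
23 | methyl (2Z,4S,5S,6S,7R)-2-(bromomethyl)-6-ethenyl-5-[3-(4-methoxyphenoxy)prop-1-en-2-yl]-6-methyl-7-(2-methylpropanoyloxy)-8-oxo-4-(triethylsilyloxy)oct-2-enoate | C=C[C@@]([C@@H](OC(=O)C(C)C)C=O)(C)[C@H](C(=C)COc1ccc(OC)cc1)[C@@H](O[Si](CC)(CC)CC)/C=C(\CBr)C(=O)OC | intermediate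
24 | methyl (5S,6R,7R,8S,9R,10S)-8-hydroxy-9-isobutyryloxy-15-(4-methoxyphenoxy)-6-(triethylsilyloxy)elema-1,3,11(13)-trien-12-oate | C=C[C@@]1(C)[C@H](C(=C)COc2ccc(OC)cc2)[C@@H](O[Si](CC)(CC)CC)[C@H](C(=C)C(=O)OC)[C@H](O)[C@@H]1OC(=O)C(C)C | intermediate
25 | (5S,6R,7R,8S,9R,10S)-9-isobutyryloxy-15-(4-methoxyphenoxy)-6-(triethylsilyloxy)elema-1,3,11(13)-trien-12,8-olide | C=C[C@@]1(C)[C@H](C(=C)COc3ccc(OC)cc3)[C@@H](O[Si](CC)(CC)CC)[C@@H]2C(=C)C(=O)O[C@@H]2[C@@H]1OC(=O)C(C)C | intermediate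
26 | (5S,6R,7R,8S,9R,10S)-15-hydroxy-9-isobutyryloxy-6-(triethylsilyloxy)elema-1,3,11(13)-trien-12,8-olide | C=C[C@@]1(C)[C@H](C(=C)CO)[C@@H](O[Si](CC)(CC)CC)[C@@H]2C(=C)C(=O)O[C@@H]2[C@@H]1OC(=O)C(C)C | intermediate
27 | (5S,6R,7S,8S,9R,10S)-6,15-dihydroxy-9-isobutyryloxyelema-1,3,11(13)-trien-12,8-olide (CNP0298885.1) | C=C[C@@]1(C)[C@H](C(=C)CO)[C@@H](O)[C@@H]2C(=C)C(=O)O[C@@H]2[C@@H]1OC(=O)C(C)C | target

Total step count: 20. Longest linear sequence: 19 steps (steps 2–20, from 5); step 1 lies on the short branch that joins at step 6.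

Steps most likely to fail

Step 19 (ring closure). The closure may suffer from poor facial selectivity, from trans fusion if the allylchromium unit loses its geometry, or from migration of the isobutyryl group onto the new C8 alkoxide. The fallback is an intramolecular allylboration. It sets out from alcohol 22: palladium-catalysed borylation of the allylic bromide (B2pin2, Pd2(dba)3 as source of zerovalent palladium, toluene, 50 °C) would give the allyl pinacolboronate F1, and Dess–Martin oxidation would give the formyl allylboronate F2. This should cyclize on gentle warming through the same closed chair array, without a low-valent metal, to the cyclic borate F3. Aqueous work-up cleaves F3 to hydroxy ester 24, and acid-catalysed lactonization rejoins the route at 25.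

Step 7 (dianionic rearrangement). Enolization to the tetrasubstituted dianion may be incomplete, or the aryloxide may be lost by a competing SN2′ cyclization, or the diastereoselectivity may be low. The fallback is a silyl ketene acetal Ireland–Claisen rearrangement. It sets out from ester 10: silylation of the C9 hydroxyl (tBuMe2SiOTf, 2,6-lutidine) would give F4, and enolization with LiN(iPr)2 in THF/1,3-dimethyl-3,4,5,6-tetrahydro-2(1H)-pyrimidinone with Me3SiCl would give the silyl ketene acetal F5 (C9 branch cis to OSiMe3). F5 should rearrange at 23–60 °C under control of the allylic dioxolane centre to the silyl ester F6. Treatment with Bu4NF removes both silyl groups and returns acid 12.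

Step 15 (vinylalumination). Addition to the hindered α-silyloxy aldehyde may be slow, and silyl migration or reduction of the aldehyde may intervene. The fallback is an aldol/selenoxide elimination. It sets out from aldehyde 19: aldol addition of the lithium enolate of methyl 3-(phenylselanyl)propanoate (LiN(iPr)2, THF, −78 °C) would give the β-hydroxy selenide F7. Oxidation with H2O2 gives selenoxide F8, which should undergo syn-elimination at 23 °C and return to the route at 20.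

Further compounds
F1 | step 19 | methyl (2E,4S,5S,6S,7R)-6-ethenyl-8-hydroxy-5-[3-(4-methoxyphenoxy)prop-1-en-2-yl]-6-methyl-7-(2-methylpropanoyloxy)-2-[(4,4,5,5-tetramethyl-1,3,2-dioxaborolan-2-yl)methyl]-4-(triethylsilyloxy)oct-2-enoate | C=C[C@@]([C@@H](OC(=O)C(C)C)CO)(C)[C@H](C(=C)COc1ccc(OC)cc1)[C@@H](O[Si](CC)(CC)CC)/C=C(\CB1OC(C)(C)C(C)(C)O1)C(=O)OC
F2 | step 19 | 8-oxo analogue of F1 (formyl allylboronate) | C=C[C@@]([C@@H](OC(=O)C(C)C)C=O)(C)[C@H](C(=C)COc1ccc(OC)cc1)[C@@H](O[Si](CC)(CC)CC)/C=C(\CB1OC(C)(C)C(C)(C)O1)C(=O)OC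
F3 | step 19 | pinacol borate ester of 24 at O8 | C=C[C@@]1(C)[C@H](C(=C)COc2ccc(OC)cc2)[C@@H](O[Si](CC)(CC)CC)[C@H](C(=C)C(=O)OC)[C@H](OB2OC(C)(C)C(C)(C)O2)[C@@H]1OC(=O)C(C)C
F4 | step 7 | tert-butyldimethylsilyl ether of 10 at the C9 hydroxyl | O=C(OC/C(COc1ccc(OC)cc1)=C/[C@H]1OC(C)(C)OC1)[C@H](C)[C@@H](O[Si](C)(C)C(C)(C)C)COCc1ccc(OC)cc1
F5 | step 7 | trimethylsilyl ketene acetal of F4 (C9 branch cis to OSiMe3) | C[Si](C)(C)O/C(OC/C(COc1ccc(OC)cc1)=C/[C@H]1OC(C)(C)OC1)=C(C)\[C@@H](O[Si](C)(C)C(C)(C)C)COCc1ccc(OC)cc1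
F6 | step 7 | trimethylsilyl ester of the C9 tert-butyldimethylsilyl ether of 12 | C[Si](C)(C)OC(=O)[C@@]([C@@H](O[Si](C)(C)C(C)(C)C)COCc1ccc(OC)cc1)(C)[C@H](C(=C)COc1ccc(OC)cc1)[C@H]1OC(C)(C)OC1
F7 | step 15 | β-hydroxy selenide: 2-[(phenylselanyl)methyl] analogue of 20 lacking the methylidene | C=C[C@@]([C@@H](OC(=O)C(C)C)COCc1ccc(OC)cc1)(C)[C@H](C(=C)COc1ccc(OC)cc1)[C@@H](O[Si](CC)(CC)CC)C(O)C(C[Se]c1ccccc1)C(=O)OC
F8 | step 15 | selenoxide of F7 | C=C[C@@]([C@@H](OC(=O)C(C)C)COCc1ccc(OC)cc1)(C)[C@H](C(=C)COc1ccc(OC)cc1)[C@@H](O[Si](CC)(CC)CC)C(O)C(C[Se](=O)c1ccccc1)C(=O)OC
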